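**Retrosynthetic overview**

1. The target is reached by global desilylation of a flavanone whose ring C is closed last, at C4–C4a, by intramolecular Friedel–Crafts acylation of a (3S)-3-aryl-3-aryloxypropanoic acid that already holds O1–C2 and the C2 stereocentre.
2. Ring A is built, not substituted: a prenyl siloxyalkyne is inserted into the C(=O)–CH bond of a 3-alkoxycyclobutenone that carries O1 and C2, making C5–C6 and C7–C8 and the whole benzene ring.
3. The cyclobutenone ether comes from an (S)-β-hydroxy ester (asymmetric transfer hydrogenation of the aryl β-keto ester made from 3,4-dihydroxybenzoic acid) and 3-ethoxycyclobutenone; the alkyne comes from ethyl 4-methylpent-3-enoate by ynolate homologation.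
4. The strategy rests on this feature: ring A is a 1,3,5-trioxygenated benzene (O1 on C8a, O5, O7) whose prenyl carbon C6 lies between C5 and C7 and para to C8a. C4a and C8 are therefore equivalent until acylation, the annulation fixes the prenyl position by connectivity, and either ortho carbon can close the pyranone.
5. Order of rings: ring B (bought) → ring A (step 6) → ring C (step 8).

Key step: step 6

Assumption: the transfer hydrogenation of the aryl β-keto ester is taken to follow the aryl ketone model, the (S,S)-ligand giving the (S)-carbinol; no bond at that carbon is touched afterwards, so it becomes (2S) in the target.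

**Route**

Step 1
Reactants: 1 3,4-dihydroxybenzoic acid
Product: 3 3,4-bis(tert-butyldimethylsilyloxy)benzoic acid, via silyl ester 2 (not isolated)
Conditions: TBSCl, imidazole, DMF, rt; then AcOH/THF/H2O, rt
Reagents that add atoms: tert-butyldimethylsilyl chloride (TBSCl), CC(C)(C)[Si](C)(C)Cl
Why: Silyl ether protection of all three acidic hydroxyls, then mild acidic hydrolysis that cleaves only the labile silyl ester and leaves the aryl silyl ethers.

Step 2
Reactants: 3 3,4-bis(tert-butyldimethylsilyloxy)benzoic acid; 4 Meldrum's acid (2,2-dimethyl-1,3-dioxane-4,6-dione)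
Product: 6 prop-2-en-1-yl 3-[3,4-bis(tert-butyldimethylsilyloxy)phenyl]-3-oxopropanoate, via acyl Meldrum's acid 5 (not isolated)
Conditions: DCC, DMAP, CH2Cl2, 0 °C to rt; filter; then allyl alcohol, toluene, 90 °C
Reagents that add atoms: allyl alcohol, C=CCO
Why: Carbodiimide C-acylation of Meldrum's acid and thermal fragmentation of 5 to an acylketene that allyl alcohol traps with loss of acetone and CO2 (Oikawa–Yonemitsu β-keto ester synthesis), under neutral conditions that the aryl silyl ethers tolerate.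

Step 3
Reactants: 6 prop-2-en-1-yl 3-[3,4-bis(tert-butyldimethylsilyloxy)phenyl]-3-oxopropanoate
Product: 7 prop-2-en-1-yl (3S)-3-[3,4-bis(tert-butyldimethylsilyloxy)phenyl]-3-hydroxypropanoate
Conditions: RuCl(p-cymene)[(S,S)-TsDPEN] (1 mol %), HCO2H/Et3N (5:2), DMF, 30 °C
Reagents that add atoms: none
Why: Noyori–Ikariya asymmetric transfer hydrogenation, in which the (S,S)-ligand complex delivers hydride to the Re face of the aryl ketone through the CH/π-organised outer-sphere transition state and so sets the (S)-carbinol that becomes C2, while the allyl ester alkene and the aryl silyl ethers are inert to the ruthenium hydride.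

Step 4
Reactants: 7 prop-2-en-1-yl (3S)-3-[3,4-bis(tert-butyldimethylsilyloxy)phenyl]-3-hydroxypropanoate; 8 3-ethoxycyclobut-2-en-1-one
Product: 9 prop-2-en-1-yl (3S)-3-[3,4-bis(tert-butyldimethylsilyloxy)phenyl]-3-[(3-oxocyclobut-1-en-1-yl)oxy]propanoate
Conditions: 8 (3 equiv), PPTS (10 mol %), toluene, 5 Å MS, 40 °C
Reagents that add atoms: none
Why: Acid-catalysed transetherification of a vinylogous ester (addition of the alcohol to C3 of the O-protonated cyclobutenone and loss of ethanol, pulled by the sieves and the excess of 8); the new bond is O–C(sp2), so the carbinol configuration is retained, and the temperature stays below that of cyclobutenone ring opening.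

Step 5
Reactants: 10 ethyl 4-methylpent-3-enoate
Product: 12 triisopropyl[(5-methylhex-4-en-1-yn-1-yl)oxy]silane, via lithium ynolate 11 (not isolated)
Conditions: CH2Br2, LiTMP, THF, −78 °C; add 10; LiN(SiMe3)2; n-BuLi, −78 °C to rt; then i-Pr3SiCl, 0 °C
Reagents that add atoms: dibromomethane, BrCBr; triisopropylsilyl chloride (TIPSCl), CC(C)[Si](Cl)(C(C)C)C(C)C
Why: Kowalski ester homologation, in which dibromomethyllithium adds to the ester, the derived dibromo enolate undergoes bromine–lithium exchange and 1,2-shift of the prenyl group to give ynolate 11, and the bulky silyl chloride silylates on oxygen.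

Step 6
Reactants: 9 prop-2-en-1-yl (3S)-3-[3,4-bis(tert-butyldimethylsilyloxy)phenyl]-3-[(3-oxocyclobut-1-en-1-yl)oxy]propanoate; 12 triisopropyl[(5-methylhex-4-en-1-yn-1-yl)oxy]silane
Product: 17 prop-2-en-1-yl (3S)-3-[3,4-bis(tert-butyldimethylsilyloxy)phenyl]-3-[3-hydroxy-4-(3-methylbut-2-en-1-yl)-5-(triisopropylsilyloxy)phenoxy]propanoate, via vinylketene 13 (not isolated), via vinylcyclobutenone 14 (not isolated), via dienylketene 15 (not isolated), via cyclohexadienone 16 (not isolated)
Conditions: 12 (1.5 equiv), toluene, 80 °C then 110 °C, argon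
Reagents that add atoms: none
Why: Heating should open cyclobutenone 9 by 4π conrotatory cleavage of its C(=O)–CH2 bond to the alkoxyvinylketene 13, whose ketene C=C adds ynol ether 12 in a polarity-governed [2+2] cycloaddition to give 14; strain then drives a second 4π opening to dienylketene 15, a 6π disrotatory electrocyclisation gives 16, and tautomerisation to phenol 17 makes the cascade irreversible. The closest known reaction type is the Danheiser benzannulation of cyclobutenones with siloxyalkynes, which gives resorcinol monosilyl ethers. Ring A, the only ring formed, closes by 6π electrocyclisation at the bond between the former carbonyl carbon and the former CH2 carbon (the later C5–C4a bond), after the two new skeletal bonds C5–C6 and C7–C8 have been made in the [2+2] step. No stereocentre is created, since the sp3 ring carbon of 14 is lost on ring opening, and the existing centre at the ether carbon is not involved because the medium is neutral and aprotic. The selectivity needed is regiochemical: the nucleophilic prenyl-bearing carbon of the ynol ether must bond to the electrophilic ketene carbonyl carbon and the oxygen-bearing carbon to the ketene α-carbon, which the donor oxygen of the siloxyalkyne secures, placing the prenyl group between the new hydroxyl and the siloxy carbon and para to the ether oxygen. The alkyne is used in excess so that the vinylketene is intercepted before it can dimerise or be trapped by product phenol.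

Step 7
Reactants: 17 prop-2-en-1-yl (3S)-3-[3,4-bis(tert-butyldimethylsilyloxy)phenyl]-3-[3-hydroxy-4-(3-methylbut-2-en-1-yl)-5-(triisopropylsilyloxy)phenoxy]propanoate
Product: 18 (3S)-3-[3,4-bis(tert-butyldimethylsilyloxy)phenyl]-3-[3-hydroxy-4-(3-methylbut-2-en-1-yl)-5-(triisopropylsilyloxy)phenoxy]propanoic acid
Conditions: Pd(PPh3)4 (5 mol %), morpholine, THF, rt; pH 4 buffer work-up
Reagents that add atoms: none
Why: Tsuji–Trost deallylation, in which zerovalent palladium ionises the allyl ester to a π-allyl complex that morpholine captures, freeing the acid under neutral conditions that spare the silyl ethers, the base-sensitive β-aryloxy ester motif and the C-prenyl group.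

Step 8
Reactants: 18 (3S)-3-[3,4-bis(tert-butyldimethylsilyloxy)phenyl]-3-[3-hydroxy-4-(3-methylbut-2-en-1-yl)-5-(triisopropylsilyloxy)phenoxy]propanoic acid
Product: 20 (2S)-2-[3,4-bis(tert-butyldimethylsilyloxy)phenyl]-5-hydroxy-6-(3-methylbut-2-en-1-yl)-7-(triisopropylsilyloxy)-2,3-dihydro-4H-chromen-4-one, via mixed anhydride 19 (not isolated)
Conditions: TFAA, 2,6-di-tert-butyl-4-methylpyridine, CH2Cl2, −20 to 0 °C; then aq. NaHCO3
Reagents that add atoms: none
Why: Intramolecular Friedel–Crafts acylation through the acyl trifluoroacetate, in which the ring A carbon between the ether oxygen and the free hydroxyl, activated ortho/para by all three oxygens, attacks the acyl carbon (6-exo-trig) much faster than the less activated ring B could close a five-membered ring; the hindered pyridine keeps free acid low to spare the benzylic ether and the prenylphenol, and closure at the other ortho carbon would only exchange the silyl position and lead to the same target.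

Step 9
Reactants: 20 (2S)-2-[3,4-bis(tert-butyldimethylsilyloxy)phenyl]-5-hydroxy-6-(3-methylbut-2-en-1-yl)-7-(triisopropylsilyloxy)-2,3-dihydro-4H-chromen-4-one
Product: 21 (2S)-2-(3,4-dihydroxyphenyl)-5,7-dihydroxy-6-(3-methylbut-2-en-1-yl)-2,3-dihydro-4H-chromen-4-one
Conditions: TBAF, AcOH (1:1), THF, 0 °C to rt
Reagents that add atoms: none
Why: Fluoride-mediated cleavage of the three aryl silyl ethers, with acetic acid buffering the phenoxides so that the flavanone should neither open to the chalcone (which would racemise C2 and scramble 6- against 8-prenyl) nor cyclise at the prenyl group.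

**Compound list**

1 | 3,4-dihydroxybenzoic acid | OC(=O)c1ccc(O)c(O)c1 | starting material
2 | tert-butyldimethylsilyl 3,4-bis(tert-butyldimethylsilyloxy)benzoate | CC(C)(C)[Si](C)(C)OC(=O)c1ccc(O[Si](C)(C)C(C)(C)C)c(O[Si](C)(C)C(C)(C)C)c1 | intermediate (not isolated)
3 | 3,4-bis(tert-butyldimethylsilyloxy)benzoic acid | OC(=O)c1ccc(O[Si](C)(C)C(C)(C)C)c(O[Si](C)(C)C(C)(C)C)c1 | intermediate
4 | Meldrum's acid (2,2-dimethyl-1,3-dioxane-4,6-dione) | CC1(C)OC(=O)CC(=O)O1 | starting material
5 | 5-{[3,4-bis(tert-butyldimethylsilyloxy)phenyl](hydroxy)methylidene}-2,2-dimethyl-1,3-dioxane-4,6-dione | CC1(C)OC(=O)C(=C(O)c2ccc(O[Si](C)(C)C(C)(C)C)c(O[Si](C)(C)C(C)(C)C)c2)C(=O)O1 | intermediate (not isolated)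
6 | prop-2-en-1-yl 3-[3,4-bis(tert-butyldimethylsilyloxy)phenyl]-3-oxopropanoate | C=CCOC(=O)CC(=O)c1ccc(O[Si](C)(C)C(C)(C)C)c(O[Si](C)(C)C(C)(C)C)c1 | intermediate
7 | prop-2-en-1-yl (3S)-3-[3,4-bis(tert-butyldimethylsilyloxy)phenyl]-3-hydroxypropanoate | C=CCOC(=O)C[C@@H](c1ccc(O[Si](C)(C)C(C)(C)C)c(O[Si](C)(C)C(C)(C)C)c1)O | intermediate
8 | 3-ethoxycyclobut-2-en-1-one | CCOC1=CC(=O)C1 | starting material
9 | prop-2-en-1-yl (3S)-3-[3,4-bis(tert-butyldimethylsilyloxy)phenyl]-3-[(3-oxocyclobut-1-en-1-yl)oxy]propanoate | C=CCOC(=O)C[C@@H](c1ccc(O[Si](C)(C)C(C)(C)C)c(O[Si](C)(C)C(C)(C)C)c1)OC1=CC(=O)C1 | intermediate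
10 | ethyl 4-methylpent-3-enoate | CCOC(=O)CC=C(C)C | starting material
11 | lithium 5-methylhex-4-en-1-yn-1-olate | CC(C)=CCC#C[O-].[Li+] | intermediate (not isolated)
12 | triisopropyl[(5-methylhex-4-en-1-yn-1-yl)oxy]silane | CC(C)=CCC#CO[Si](C(C)C)(C(C)C)C(C)C | intermediate
13 | prop-2-en-1-yl (3S)-3-[3,4-bis(tert-butyldimethylsilyloxy)phenyl]-3-[(4-oxobuta-1,3-dien-2-yl)oxy]propanoate | C=CCOC(=O)C[C@@H](c1ccc(O[Si](C)(C)C(C)(C)C)c(O[Si](C)(C)C(C)(C)C)c1)OC(=C)C=C=O | intermediate (not isolated)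
14 | prop-2-en-1-yl (3S)-3-[3,4-bis(tert-butyldimethylsilyloxy)phenyl]-3-({1-[3-(3-methylbut-2-en-1-yl)-4-oxo-2-(triisopropylsilyloxy)cyclobut-2-en-1-yl]ethenyl}oxy)propanoate (ring sp3 carbon unassigned) | C=CCOC(=O)C[C@@H](c1ccc(O[Si](C)(C)C(C)(C)C)c(O[Si](C)(C)C(C)(C)C)c1)OC(=C)C1C(=O)C(CC=C(C)C)=C1O[Si](C(C)C)(C(C)C)C(C)C | intermediate (not isolated)
15 | prop-2-en-1-yl (3S)-3-[3,4-bis(tert-butyldimethylsilyloxy)phenyl]-3-{[(3E)-5-(3-methylbut-2-en-1-yl)-6-oxo-4-(triisopropylsilyloxy)hexa-1,3,5-trien-2-yl]oxy}propanoate (ketenyl and alkoxyvinyl groups cis on the central double bond) | C=CCOC(=O)C[C@@H](c1ccc(O[Si](C)(C)C(C)(C)C)c(O[Si](C)(C)C(C)(C)C)c1)OC(=C)/C=C(O[Si](C(C)C)(C(C)C)C(C)C)\C(CC=C(C)C)=C=O | intermediate (not isolated)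
16 | prop-2-en-1-yl (3S)-3-[3,4-bis(tert-butyldimethylsilyloxy)phenyl]-3-{[4-(3-methylbut-2-en-1-yl)-5-oxo-3-(triisopropylsilyloxy)cyclohexa-1,3-dien-1-yl]oxy}propanoate | C=CCOC(=O)C[C@@H](c1ccc(O[Si](C)(C)C(C)(C)C)c(O[Si](C)(C)C(C)(C)C)c1)OC1=CC(O[Si](C(C)C)(C(C)C)C(C)C)=C(CC=C(C)C)C(=O)C1 | intermediate (not isolated)
17 | prop-2-en-1-yl (3S)-3-[3,4-bis(tert-butyldimethylsilyloxy)phenyl]-3-[3-hydroxy-4-(3-methylbut-2-en-1-yl)-5-(triisopropylsilyloxy)phenoxy]propanoate | C=CCOC(=O)C[C@@H](c1ccc(O[Si](C)(C)C(C)(C)C)c(O[Si](C)(C)C(C)(C)C)c1)Oc1cc(O)c(CC=C(C)C)c(O[Si](C(C)C)(C(C)C)C(C)C)c1 | intermediate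
18 | (3S)-3-[3,4-bis(tert-butyldimethylsilyloxy)phenyl]-3-[3-hydroxy-4-(3-methylbut-2-en-1-yl)-5-(triisopropylsilyloxy)phenoxy]propanoic acid | OC(=O)C[C@@H](c1ccc(O[Si](C)(C)C(C)(C)C)c(O[Si](C)(C)C(C)(C)C)c1)Oc1cc(O)c(CC=C(C)C)c(O[Si](C(C)C)(C(C)C)C(C)C)c1 | intermediate
19 | (3S)-3-[3,4-bis(tert-butyldimethylsilyloxy)phenyl]-3-[3-hydroxy-4-(3-methylbut-2-en-1-yl)-5-(triisopropylsilyloxy)phenoxy]propanoic trifluoroacetic anhydride | O=C(C[C@@H](c1ccc(O[Si](C)(C)C(C)(C)C)c(O[Si](C)(C)C(C)(C)C)c1)Oc1cc(O)c(CC=C(C)C)c(O[Si](C(C)C)(C(C)C)C(C)C)c1)OC(=O)C(F)(F)F | intermediate (not isolated)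
20 | (2S)-2-[3,4-bis(tert-butyldimethylsilyloxy)phenyl]-5-hydroxy-6-(3-methylbut-2-en-1-yl)-7-(triisopropylsilyloxy)-2,3-dihydro-4H-chromen-4-one | CC(C)=CCc1c(O[Si](C(C)C)(C(C)C)C(C)C)cc2c(c1O)C(=O)C[C@@H](c1ccc(O[Si](C)(C)C(C)(C)C)c(O[Si](C)(C)C(C)(C)C)c1)O2 | intermediate
21 | (2S)-2-(3,4-dihydroxyphenyl)-5,7-dihydroxy-6-(3-methylbut-2-en-1-yl)-2,3-dihydro-4H-chromen-4-one | CC(C)=CCc1c(O)cc2c(c1O)C(=O)C[C@@H](c1ccc(O)c(O)c1)O2 | target

**Step count**

Total: 9 steps. Longest linear sequence: 8 steps (steps 1, 2, 3, 4, 6, 7, 8, 9); the alkyne branch is step 5.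

**Steps most likely to fail**

1. Step 6 (key benzannulation). The alkoxyvinylketene may be consumed by self-condensation or by addition of product phenol before it meets the alkyne, and the benzylic vinylogous ester may ionise or eliminate on heating.
Fallback: ring A is taken from phloroglucinol and joined to C2 by Mitsunobu inversion, setting out from keto ester 6 and coming back at target 21. Keto ester 6 is reduced as in step 3 but with RuCl(p-cymene)[(R,R)-TsDPEN] to prop-2-en-1-yl (3R)-3-[3,4-bis(tert-butyldimethylsilyloxy)phenyl]-3-hydroxypropanoate F1. Commercial phloroglucinol is C-prenylated (2-methylbut-3-en-2-ol, BF3·OEt2, dioxane, rt) to 2-(3-methylbut-2-en-1-yl)benzene-1,3,5-triol F2 and silylated (TIPSOTf, 2,6-lutidine, CH2Cl2) to 2-(3-methylbut-2-en-1-yl)-1,3,5-tris(triisopropylsilyloxy)benzene F3. The unhindered silyl ether para to the prenyl group should then be removed selectively with one equivalent of TBAF at −78 °C to give 4-(3-methylbut-2-en-1-yl)-3,5-bis(triisopropylsilyloxy)phenol F4. Mitsunobu coupling of F1 with F4 (PPh3, DIAD, toluene, 0 °C) should give, with inversion, prop-2-en-1-yl (3S)-3-[3,4-bis(tert-butyldimethylsilyloxy)phenyl]-3-[4-(3-methylbut-2-en-1-yl)-3,5-bis(triisopropylsilyloxy)phenoxy]propanoate F5. Deallylation under the conditions of step 7 gives (3S)-3-[3,4-bis(tert-butyldimethylsilyloxy)phenyl]-3-[4-(3-methylbut-2-en-1-yl)-3,5-bis(triisopropylsilyloxy)phenoxy]propanoic acid F6. Acylation under the conditions of step 8, where the two ortho carbons are now identical, gives (2S)-2-[3,4-bis(tert-butyldimethylsilyloxy)phenyl]-6-(3-methylbut-2-en-1-yl)-5,7-bis(triisopropylsilyloxy)-2,3-dihydro-4H-chromen-4-one F7, and the conditions of step 9 give 21.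

2. Step 4 (alkoxy exchange on the cyclobutenone). The acid may ionise the electron-rich benzylic C–O bond (racemisation or elimination to the cinnamate) or cleave the strained enone, and the exchange equilibrium may not be driven to completion.
Fallback: the ether is made at the stereocentre instead of at the vinyl carbon, setting out from 6 and 8 and coming back at 9. 3-Ethoxycyclobutenone 8 is hydrolysed (1 M HCl, THF, rt) to cyclobutane-1,3-dione F8. Its acidic enol is alkylated under Mitsunobu conditions (PPh3, DIAD, THF, 0 °C) by the enantiomeric alcohol prop-2-en-1-yl (3R)-3-[3,4-bis(tert-butyldimethylsilyloxy)phenyl]-3-hydroxypropanoate F1, prepared from 6 as described above, with inversion to give 9.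

3. Step 8 (Friedel–Crafts closure). Acid liberated during acylation may ionise the benzylic aryl ether (racemisation or fragmentation) or promote cyclisation of the prenyl group onto the neighbouring hydroxyl, and the buffered mixed anhydride may acylate too slowly.
Fallback: the C4–C4a bond is made by an anionic Parham-type cyclisation, setting out from acid 18 and coming back at 20. Acid 18 is coupled with N,O-dimethylhydroxylamine hydrochloride (EDC·HCl, HOBt, N-methylmorpholine, CH2Cl2, 0 °C) to give (3S)-3-[3,4-bis(tert-butyldimethylsilyloxy)phenyl]-3-[3-hydroxy-4-(3-methylbut-2-en-1-yl)-5-(triisopropylsilyloxy)phenoxy]-N-methoxy-N-methylpropanamide F9. Amine-directed ortho-bromination of the phenol (NBS, catalytic i-Pr2NH, CH2Cl2, −78 °C) should give (3S)-3-[3,4-bis(tert-butyldimethylsilyloxy)phenyl]-3-[2-bromo-3-hydroxy-4-(3-methylbut-2-en-1-yl)-5-(triisopropylsilyloxy)phenoxy]-N-methoxy-N-methylpropanamide F10. Treatment with t-BuLi (3.3 equiv, THF, −78 °C) deprotonates the phenol and exchanges bromine for lithium, and the aryllithium should add to the Weinreb amide through a six-membered chelate to give 20 on work-up.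

**Further compounds**

F1 | step 6 | prop-2-en-1-yl (3R)-3-[3,4-bis(tert-butyldimethylsilyloxy)phenyl]-3-hydroxypropanoate | C=CCOC(=O)C[C@H](c1ccc(O[Si](C)(C)C(C)(C)C)c(O[Si](C)(C)C(C)(C)C)c1)O
F2 | step 6 | 2-(3-methylbut-2-en-1-yl)benzene-1,3,5-triol | CC(C)=CCc1c(O)cc(O)cc1O
F3 | step 6 | 2-(3-methylbut-2-en-1-yl)-1,3,5-tris(triisopropylsilyloxy)benzene | CC(C)=CCc1c(O[Si](C(C)C)(C(C)C)C(C)C)cc(O[Si](C(C)C)(C(C)C)C(C)C)cc1O[Si](C(C)C)(C(C)C)C(C)C
F4 | step 6 | 4-(3-methylbut-2-en-1-yl)-3,5-bis(triisopropylsilyloxy)phenol | CC(C)=CCc1c(O[Si](C(C)C)(C(C)C)C(C)C)cc(O)cc1O[Si](C(C)C)(C(C)C)C(C)C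
F5 | step 6 | prop-2-en-1-yl (3S)-3-[3,4-bis(tert-butyldimethylsilyloxy)phenyl]-3-[4-(3-methylbut-2-en-1-yl)-3,5-bis(triisopropylsilyloxy)phenoxy]propanoate | C=CCOC(=O)C[C@@H](c1ccc(O[Si](C)(C)C(C)(C)C)c(O[Si](C)(C)C(C)(C)C)c1)Oc1cc(O[Si](C(C)C)(C(C)C)C(C)C)c(CC=C(C)C)c(O[Si](C(C)C)(C(C)C)C(C)C)c1
F6 | step 6 | (3S)-3-[3,4-bis(tert-butyldimethylsilyloxy)phenyl]-3-[4-(3-methylbut-2-en-1-yl)-3,5-bis(triisopropylsilyloxy)phenoxy]propanoic acid | OC(=O)C[C@@H](c1ccc(O[Si](C)(C)C(C)(C)C)c(O[Si](C)(C)C(C)(C)C)c1)Oc1cc(O[Si](C(C)C)(C(C)C)C(C)C)c(CC=C(C)C)c(O[Si](C(C)C)(C(C)C)C(C)C)c1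
F7 | step 6 | (2S)-2-[3,4-bis(tert-butyldimethylsilyloxy)phenyl]-6-(3-methylbut-2-en-1-yl)-5,7-bis(triisopropylsilyloxy)-2,3-dihydro-4H-chromen-4-one | CC(C)=CCc1c(O[Si](C(C)C)(C(C)C)C(C)C)cc2c(c1O[Si](C(C)C)(C(C)C)C(C)C)C(=O)C[C@@H](c1ccc(O[Si](C)(C)C(C)(C)C)c(O[Si](C)(C)C(C)(C)C)c1)O2
F8 | step 4 | cyclobutane-1,3-dione | O=C1CC(=O)C1
F9 | step 8 | (3S)-3-[3,4-bis(tert-butyldimethylsilyloxy)phenyl]-3-[3-hydroxy-4-(3-methylbut-2-en-1-yl)-5-(triisopropylsilyloxy)phenoxy]-N-methoxy-N-methylpropanamide | CON(C)C(=O)C[C@@H](c1ccc(O[Si](C)(C)C(C)(C)C)c(O[Si](C)(C)C(C)(C)C)c1)Oc1cc(O)c(CC=C(C)C)c(O[Si](C(C)C)(C(C)C)C(C)C)c1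
F10 | step 8 | (3S)-3-[3,4-bis(tert-butyldimethylsilyloxy)phenyl]-3-[2-bromo-3-hydroxy-4-(3-methylbut-2-en-1-yl)-5-(triisopropylsilyloxy)phenoxy]-N-methoxy-N-methylpropanamide | CON(C)C(=O)C[C@@H](c1ccc(O[Si](C)(C)C(C)(C)C)c(O[Si](C)(C)C(C)(C)C)c1)Oc1cc(O[Si](C(C)C)(C(C)C)C(C)C)c(CC=C(C)C)c(O)c1Br
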